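**Plan**
- Retrosynthesis: the catechol is first masked as a diphenylmethylene ketal. Both prenyl groups are then cut at C1''–C2'', the bond between the benzylic CH2 and the alkenyl CH, on C6 and on C8.
- Enabling feature: each C1'' sits on ring A ortho to a free phenol oxygen (O7 for the C8 arm, O7 or O5 for the C6 arm). Each is therefore a latent ortho-quinone methide methylene that can accept a 2-methylprop-1-enyl group from boron.
- The two Ar–CH2 bonds (C6–C1'', C8–C1'') are cut next by a retro-Mannich disconnection to ketal-protected quercetin, formaldehyde and dimethylamine.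
- Forward: no ring is built, since the flavonol core comes intact from quercetin. The order is ketalisation, double aminomethylation, twofold quaternisation/elimination/alkenyl transfer, ketal hydrolysis.
- Stereochemistry: the target has no stereocentre, and both alkenes end in two identical methyl groups, so no geometry has to be set.

Key step: step 3

Assumption: in steps 2 and 3 the two ring A positions react one after the other. C8 is drawn as reacting first in each case; the opposite order would converge on the same products 7 and 14. Step 2 consumes two equivalents each of 3 and 4, and step 3 consumes two equivalents each of 8 and 9. Compound 5 stands for the formaldehyde–dimethylamine adduct that ionises to the N,N-dimethylmethaniminium electrophile; it forms once for each arm.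

**Step 1**
Reactants: 1 quercetin
Product: 2 3',4'-O-(diphenylmethylene)quercetin
Conditions: Ph2CCl2 (1.5 equiv), Ph2O, 175 °C, N2
Reagents that add atoms: dichlorodiphenylmethane, ClC(Cl)(c1ccccc1)c1ccccc1
Why: Ketalisation of a catechol with a gem-dichloride; only the 3',4'-hydroxyl pair can close a five-membered 1,3-dioxole by two successive chloride displacements through a diphenyl-stabilised cation, and this is the standard selective protection of quercetin.

**Step 2**
Reactants: 2 3',4'-O-(diphenylmethylene)quercetin; 3 formaldehyde; 4 dimethylamine
Product: 7 6,8-bis[(dimethylamino)methyl]-3',4'-O-(diphenylmethylene)quercetin, via (dimethylamino)methanol 5 (not isolated), via 8-mono-Mannich base 6 (not isolated)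
Conditions: 3 (37% aq., 2.5 equiv), 4 (40% aq., 2.5 equiv), EtOH/1,4-dioxane, 60 °C; product collected by precipitation
Reagents that add atoms: formaldehyde (second equivalent), C=O; dimethylamine (second equivalent), CNC
Why: Twofold phenolic Mannich aminomethylation, in which one molecule each of 3 and 4 is used per arm; the iminium ion from 5 attacks C8 and then C6, the only unsubstituted carbons of the phloroglucinol-type ring A, while the ketalised ring B has no free phenol and C2/C3 carry no hydrogen.

**Step 3**
Reactants: 7 6,8-bis[(dimethylamino)methyl]-3',4'-O-(diphenylmethylene)quercetin; 8 iodomethane; 9 2-methylprop-1-enylboronic acid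
Product: 14 3',4'-O-(diphenylmethylene)-6,8-bis(3-methylbut-2-enyl)quercetin, via bis(trimethylammonium) diiodide 10 (not isolated), via C8 ortho-quinone methide 11 (not isolated), via 8-prenyl C6-ammonium iodide 12 (not isolated), via C6 ortho-quinone methide 13 (not isolated)
Conditions: 8 (2.4 equiv), MeCN, 0 °C to rt, dark, no base; evaporate volatiles; then 9 (5 equiv), MeCN, K2CO3 (3 equiv) in portions, rt to 60 °C, Ar; aq. NH4Cl work-up
Reagents that add atoms: 2-methylprop-1-enylboronic acid (second equivalent), CC(C)=CB(O)O
Why: Each trimethylammonium group is expelled by the ortho phenoxide in a base-induced 1,4-elimination to an ortho-quinone methide; its carbonyl oxygen binds the boron of 9, and the resulting boronate passes the 2-methylprop-1-enyl group to the exocyclic methylene through a six-membered transition state, which forms the C1''–C2'' bond and restores the aromatic ring A. The closest known reaction type is the conjugate addition of alkenylboronic acids and boronates to ortho-quinone methides generated in situ from ortho-hydroxybenzyl ethers, amines or ammonium salts, here run twice in one flask with one molecule of 9 per arm. No ring is closed and no stereocentre is formed, and the transferred alkenyl carbon ends in two identical methyl groups, so no alkene geometry arises. The step needs chemoselectivity for the exocyclic methylene over C2 and C4 of the chromone; internal delivery from oxygen-bound boron, the gain of aromaticity and the absence of a free carbanion should secure this. O-Methylation is avoided by quaternising without base and removing excess 8 before K2CO3 is added; the ketal keeps ring B from binding boron, and with C6 and C8 both substituted, ring A cannot capture a quinone methide of another molecule through carbon.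

**Step 4**
Reactants: 14 3',4'-O-(diphenylmethylene)-6,8-bis(3-methylbut-2-enyl)quercetin
Product: 15 6,8-bis(3-methylbut-2-enyl)quercetin (target)
Conditions: AcOH/H2O (4:1), 90 °C, Ar, stopped as soon as 14 is consumed
Reagents that add atoms: none
Why: Acid-catalysed hydrolysis of the diaryl ketal through a diphenyl-stabilised oxocarbenium ion; acetic acid is too weak to protonate the trisubstituted prenyl alkenes at a comparable rate, and the flavonol core is inert to it.

**Compound list**
1 | quercetin (3,3',4',5,7-pentahydroxyflavone) | O=c1c(O)c(-c2ccc(O)c(O)c2)oc2cc(O)cc(O)c12 | starting material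
2 | 3',4'-O-(diphenylmethylene)quercetin; 2-(2,2-diphenyl-1,3-benzodioxol-5-yl)-3,5,7-trihydroxy-4H-chromen-4-one | O=c1c(O)c(-c2ccc3OC(c4ccccc4)(c4ccccc4)Oc3c2)oc2cc(O)cc(O)c12 | intermediate
3 | formaldehyde | C=O | starting material
4 | dimethylamine | CNC | starting material
5 | (dimethylamino)methanol, the hemiaminal source of the N,N-dimethylmethaniminium ion | CN(C)CO | intermediate (not isolated)
6 | 8-[(dimethylamino)methyl]-3',4'-O-(diphenylmethylene)quercetin | CN(C)Cc1c(O)cc(O)c2c(=O)c(O)c(-c3ccc4OC(c5ccccc5)(c5ccccc5)Oc4c3)oc12 | intermediate (not isolated)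
7 | 6,8-bis[(dimethylamino)methyl]-3',4'-O-(diphenylmethylene)quercetin | CN(C)Cc1c(O)c(CN(C)C)c2oc(-c3ccc4OC(c5ccccc5)(c5ccccc5)Oc4c3)c(O)c(=O)c2c1O | intermediate
8 | iodomethane | CI | starting material
9 | 2-methylprop-1-enylboronic acid | CC(C)=CB(O)O | starting material
10 | 6,8-bis[(trimethylammonio)methyl]-3',4'-O-(diphenylmethylene)quercetin diiodide | C[N+](C)(C)Cc1c(O)c(C[N+](C)(C)C)c2oc(-c3ccc4OC(c5ccccc5)(c5ccccc5)Oc4c3)c(O)c(=O)c2c1O.[I-].[I-] | intermediate (not isolated)
11 | C8 ortho-quinone methide: ring A as the 8-methylidene-7-oxo form, C6 still bearing CH2NMe3+ iodide, 5-OH and chromone intact | C=C1C(=O)C(C[N+](C)(C)C)=C(O)C2=C1OC(c1ccc3OC(c4ccccc4)(c4ccccc4)Oc3c1)=C(O)C2=O.[I-] | intermediate (not isolated)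
12 | 8-(3-methylbut-2-enyl)-6-[(trimethylammonio)methyl]-3',4'-O-(diphenylmethylene)quercetin iodide | C[N+](C)(C)Cc1c(O)c(CC=C(C)C)c2oc(-c3ccc4OC(c5ccccc5)(c5ccccc5)Oc4c3)c(O)c(=O)c2c1O.[I-] | intermediate (not isolated)
13 | C6 ortho-quinone methide of the 8-prenyl compound, drawn as the 6-methylidene-7-oxo tautomer | C=C1C(=O)C(CC=C(C)C)=C2OC(c3ccc4OC(c5ccccc5)(c5ccccc5)Oc4c3)=C(O)C(=O)C2=C1O | intermediate (not isolated)
14 | 3',4'-O-(diphenylmethylene)-6,8-bis(3-methylbut-2-enyl)quercetin | CC(C)=CCc1c(O)c(CC=C(C)C)c2oc(-c3ccc4OC(c5ccccc5)(c5ccccc5)Oc4c3)c(O)c(=O)c2c1O | intermediate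
15 | 6,8-bis(3-methylbut-2-enyl)quercetin; 2-(3,4-dihydroxyphenyl)-3,5,7-trihydroxy-6,8-bis(3-methylbut-2-enyl)-4H-chromen-4-one | CC(C)=CCc1c(O)c(CC=C(C)C)c2oc(-c3ccc(O)c(O)c3)c(O)c(=O)c2c1O | target

**Step count**
Total steps: 4. Longest linear sequence: 4 steps (1 → 2 → 7 → 14 → 15).

**Steps most likely to fail**

Step 3. What may go wrong:
- a phenoxide may be O-methylated during quaternisation;
- the quinone methides may be captured by phenoxide oxygen, iodide, trimethylamine or a second quinone methide faster than boron passes on its alkenyl group;
- 9 may protodeboronate.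

The fallback gives up the quinone methide and prenylates ring A directly. It sets out from 2, which is treated with 1-bromo-3-methylbut-2-ene (at least two equivalents) and NaOMe in MeOH at 0 °C to rt. C-Alkylation of the ring A phenoxide in protic medium, a known nuclear prenylation of 5,7-dihydroxyflavonoids, should place prenyl groups on C6 and C8. Mono-C- and O-prenylated isomers would have to be removed by chromatography. It rejoins the route at 14 and makes no compound outside the list (F0).

Step 4. What may go wrong: acid-promoted addition of the ortho phenols to the prenyl double bonds (chroman formation) or hydration of the alkenes may compete with ketal hydrolysis.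

The fallback moves the hydrolysis ahead of the alkenylation, so that no prenyl group ever meets hot acid. It sets out from 7 and rejoins the route at 15:
- 7 is heated in AcOH/H2O, where the protonated amines are inert, and neutralised to give 6,8-bis[(dimethylamino)methyl]quercetin F1.
- F1 is quaternised with two equivalents of 8 without base to the bis(trimethylammonium) diiodide F2.
- After removal of excess 8, F2 is treated with 9 and K2CO3 under argon. One further equivalent of 9 is supplied because the free catechol binds boron reversibly.
- The sequence should run through the C8 ortho-quinone methide F3, the 8-prenyl C6-ammonium iodide F4 and the C6 ortho-quinone methide F5, and give 15 on aqueous work-up.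

Step 2. What may go wrong: the aminomethylation may stall after the first substitution, or the product may lose dimethylamine thermally and form methylene-bridged oligomers.

The fallback installs the two arms one at a time. It sets out from 2 and rejoins the route at 12:
- 2 is treated with one equivalent each of 3 and 4 at lower temperature, and the mono-Mannich base 6 is isolated.
- 6 is quaternised with 8 to the 8-[(trimethylammonio)methyl] iodide F6.
- F6 is treated with 9 and K2CO3 and should pass through the 8-methylidene-7-oxo quinone methide F7 to 8-(3-methylbut-2-enyl)-3',4'-O-(diphenylmethylene)quercetin F8.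
- A second Mannich reaction with one more equivalent each of 3 and 4 at C6, the only ring A carbon still bearing hydrogen, should give the 6-[(dimethylamino)methyl]-8-prenyl compound F9.
- Quaternisation of F9 with 8 gives 12, from which the second half of step 3 leads through 13 to 14.

**Further compounds**
F0 | step 3 | none | none
F1 | step 4 | 6,8-bis[(dimethylamino)methyl]quercetin | CN(C)Cc1c(O)c(CN(C)C)c2oc(-c3ccc(O)c(O)c3)c(O)c(=O)c2c1O
F2 | step 4 | 6,8-bis[(trimethylammonio)methyl]quercetin diiodide | C[N+](C)(C)Cc1c(O)c(C[N+](C)(C)C)c2oc(-c3ccc(O)c(O)c3)c(O)c(=O)c2c1O.[I-].[I-]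
F3 | step 4 | C8 ortho-quinone methide of F2 (8-methylidene-7-oxo form, C6 CH2NMe3+ iodide retained) | C=C1C(=O)C(C[N+](C)(C)C)=C(O)C2=C1OC(c1ccc(O)c(O)c1)=C(O)C2=O.[I-]
F4 | step 4 | 8-(3-methylbut-2-enyl)-6-[(trimethylammonio)methyl]quercetin iodide | C[N+](C)(C)Cc1c(O)c(CC=C(C)C)c2oc(-c3ccc(O)c(O)c3)c(O)c(=O)c2c1O.[I-]
F5 | step 4 | C6 ortho-quinone methide of F4 (6-methylidene-7-oxo tautomer) | C=C1C(=O)C(CC=C(C)C)=C2OC(c3ccc(O)c(O)c3)=C(O)C(=O)C2=C1O
F6 | step 2 | 8-[(trimethylammonio)methyl]-3',4'-O-(diphenylmethylene)quercetin iodide | C[N+](C)(C)Cc1c(O)cc(O)c2c(=O)c(O)c(-c3ccc4OC(c5ccccc5)(c5ccccc5)Oc4c3)oc12.[I-]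
F7 | step 2 | C8 ortho-quinone methide of F6 (8-methylidene-7-oxo form, C6 unsubstituted) | C=C1C(=O)C=C(O)C2=C1OC(c1ccc3OC(c4ccccc4)(c4ccccc4)Oc3c1)=C(O)C2=O
F8 | step 2 | 8-(3-methylbut-2-enyl)-3',4'-O-(diphenylmethylene)quercetin | CC(C)=CCc1c(O)cc(O)c2c(=O)c(O)c(-c3ccc4OC(c5ccccc5)(c5ccccc5)Oc4c3)oc12
F9 | step 2 | 6-[(dimethylamino)methyl]-8-(3-methylbut-2-enyl)-3',4'-O-(diphenylmethylene)quercetin | CN(C)Cc1c(O)c(CC=C(C)C)c2oc(-c3ccc4OC(c5ccccc5)(c5ccccc5)Oc4c3)c(O)c(=O)c2c1O
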